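A small charge of starting material, 20 mM, makes the protic impurity count by its load, meaning the impurity as a fraction of the charge: 0.190 in spring and 6.00 in midnight.

| setting | spring | midnight | ash | oak | alder | maple |
|---|---|---|---|---|---|---|
| starting material | 20 mM | 20 mM | 20 mM | 20 mM | 20 mM | 20 mM |
| protic impurity | 3.8 mM | 120 mM | 3.00 mM | 10.0 mM | 30.0 mM | 100 mM |
| solid reagent | 0.80 equiv | 0.80 equiv | 0.800 equiv | 0.800 equiv | 0.800 equiv | 0.800 equiv |
| remark | run made earlier | run made earlier |  |  |  |  |
| time |  |  | 15 h | 15 h | 15 h | 15 h |

- spring (time / h: target / %): 0.833: 0.4; 1.33: 1.0; 2.00: 2.2; 3.00: 3.2; 5.00: 7.4; 6.00: 9.4; 10.0: 21.2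
- midnight (time / h: target / %): 0.500: 0; 1.50: 0.7; 3.00: 0; 5.00: 1.0; 6.00: 3.7; 8.00: 3.2; 10.0: 4.8

(standard deviation of a reading: 1 percentage point)

- given per volume of solution although it is solid: solid reagent
- the numbers in the tables scatter with a standard deviation of 1 percentage point
- at the start none of the solid reagent is in solution
- "hardly changes" means that all values lie within two and a half points (for a concentration: within two and a half percent of the largest)

- amount of target at the end, in percent of the starting material charged for ash, oak, alder, maple, in this order
- how the row runs (hardly changes / rises all the way / falls all the way / falls, then rises / rises, then falls)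

Hanna and I read these two runs differently. She holds that the impurity competes for dissolved reagent, so that every flask follows the upward-bending spring curve, scaled by a factor that does not change with time. For her, the spring-to-midnight ratio of 4.42 at 10.0 h measures that factor.

I hold that the impurity destroys starting material in a race with the way to target. In midnight the whole charge could consume at most 16.7% of the impurity, so its level stays close to constant and the quench is pseudo-first-order in starting material. Spring's reading of 21.2% at 10.0 h gives a net clock of 0.0238 h⁻¹ for the way to target, which lumps in the early lag and spring's own quench.

Midnight's last reading, 4.8% with a scatter of 1 percentage point, I take as the final share reaching target. The race would then have a half-life of 1.40 h, shorter than the 10.0 h elapsed. If the share is the way to target over both ways together, the crossover load, at which the quench runs as fast as the way to target, is 0.303.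

While the impurity stays near its starting level, target is then the share times the fraction of the charge consumed, and the total clock is the net clock divided by the share. At 15 h this gives me 27.7%, 23.1%, 14.8% and 5.69%. That condition suits maple, whose impurity exceeds the charge, but not ash and oak, whose charge exceeds their impurity, so their two figures are rough. Spring's quench is also counted twice in this, and the impurity's running down is left out, so I expect the low-load end to come out low.

The forecast is Hanna's number, 39%, 33%, 23% and 11%, a row that falls all the way, on her reading of “the impurity competing for dissolved reagent”.

The flask gives 31.9%, 26.7%, 16.7% and 5.96%, a row that falls all the way. Solid reagent stands at 19.1% in ash and 19.3% in maple, while starting material stands at 37.2% and 0%.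

    starting material → intermediate A (k = 0.0550 h⁻¹)
    intermediate A → target (k = 0.140 h⁻¹)
    intermediate A → intermediate B (k = 0.0110 h⁻¹)
    partner + intermediate B ⇌ intermediate C (K = 17.0 M⁻¹, k = 2.70 M⁻¹ h⁻¹)
    partner + intermediate C → intermediate D (k = 18.0 M⁻¹ h⁻¹)
    intermediate D → side product (k = 0.100 h⁻¹)
    starting material + protic impurity → quenched substrate (k = 7.60 M⁻¹ h⁻¹)
    solid reagent ⇌ partner, rate k8*(cs8 - [partner]) while solid is left; crystals form when [partner] > cs8 (solubility = 14.0 mM, k = 0.170 h⁻¹)

Ash has a load of 0.150, below the crossover load: at 3.65 h its starting material went to intermediate A 3.9 times as fast as it was quenched, and ash's target climbed from 31.9% at 15.0 h to 80.1% at 150 h. Hanna's time-free factor has its region at low loads up to 15.0 h: ash's target over oak's is 1.11 at 7.50 h and 1.19 at 15.0 h, though it grows to 1.45 at 150 h. Maple, with a load of 5.00, lies far above the crossover load: there my share is 5.71%, and maple's target stands at 5.96% at 15.0 h and 6.87% at 150 h.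

(Readings and results are calculated from invented constants; scatter was added.)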